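**Retrosynthetic overview**
- CIML C ⇐ its 5,8-bis(triethylsilyl) ether ⇐ Z-selective ring-closing metathesis at C2=C3 of the C21 acrylate; the 22-membered lactone ring is formed last.
- Acrylate ⇐ epoxy triol by lipase acylation at O21; the oxirane ring (C6–C7) is formed first, by catalyst-controlled epoxidation of an (E)-ene-1,4-diol.
- (5S,8S)-Ene-triol ⇐ key step: two successive 1,2-shifts of an alkenyl carbon from boron to carbon (lithiation–borylation). They join a C3–C5 carbenoid, a CH=CH diboron unit (C6–C7) and the C8–C22 carbenoid, and set C5 and C8.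
- C8–C22 piece ⇐ sp3–sp3 Suzuki coupling of a 5-bromopentyl ester with the alkene from (R)-propylene oxide and a heptenyl Grignard reagent (C21 bought).

Assumption: CIML C is taken as exactly the given SMILES, (2Z,5S,6R,7R,8S,21R)-6,7-epoxy-5,8-dihydroxydocos-2-en-21-olide; trans-1,2-bis(pinacolatoboryl)ethene, (+)-sparteine, the Shi ketone and the Mo alkylidene are bought reagents.

**Step 1**
Reactants: 1 5-bromopentan-1-ol
Product: 2 5-bromopentyl 2,4,6-triisopropylbenzoate
Conditions: 2,4,6-triisopropylbenzoic acid, PPh3, DIAD, THF, 0 °C → rt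
Reagents that add atoms: 2,4,6-triisopropylbenzoic acid, CC(C)c1cc(C(C)C)c(C(=O)O)c(C(C)C)c1
Why: Mitsunobu esterification of the primary alcohol needs no base, so the ω-bromide is untouched, and it installs the hindered benzoate (TIB ester) that later directs α-lithiation and acts as leaving group in the 1,2-shift.

**Step 2**
Reactants: 3 7-bromohept-1-ene; 4 (R)-2-methyloxirane
Product: 7 (R)-triethyl(dec-9-en-2-yloxy)silane, via hept-6-enylmagnesium bromide 5 (not isolated), via magnesium alkoxide 6 (not isolated)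
Conditions: Mg, THF; CuI (10 mol%), 4, −30 → 0 °C; then TESCl, imidazole, DMF, rt
Reagents that add atoms: triethylsilyl chloride, CC[Si](Cl)(CC)CC
Why: Copper-catalysed Grignard opening of the epoxide occurs at the CH2 carbon, so the bought (R) centre becomes C21 unchanged, and the alkoxide is silylated in the same flask.

**Step 3**
Reactants: 7 (R)-triethyl(dec-9-en-2-yloxy)silane; 2 5-bromopentyl 2,4,6-triisopropylbenzoate
Product: 9 (R)-14-(triethylsilyloxy)pentadecyl 2,4,6-triisopropylbenzoate, via B-alkyl-9-BBN 8 (not isolated)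
Conditions: 9-BBN, THF, rt; then 2, Pd(OAc)2 (4 mol%), PCy3 (8 mol%), K3PO4·H2O, THF, rt
Reagents that add atoms: none
Why: Anti-Markovnikov hydroboration followed by Fu-type alkyl–alkyl Suzuki–Miyaura coupling (the bulky electron-rich phosphine suppresses β-hydride elimination) joins C12 to C13 without touching a stereocentre.

**Step 4**
Reactants: 10 but-3-en-1-ol
Product: 11 but-3-enyl 2,4,6-triisopropylbenzoate
Conditions: 2,4,6-triisopropylbenzoic acid, PPh3, DIAD, THF, 0 °C → rt
Reagents that add atoms: 2,4,6-triisopropylbenzoic acid, CC(C)c1cc(C(C)C)c(C(=O)O)c(C(C)C)c1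
Why: Mitsunobu esterification as in step 1.

**Step 5 (key step)**
Reactants: 11 but-3-enyl 2,4,6-triisopropylbenzoate; 9 (R)-14-(triethylsilyloxy)pentadecyl 2,4,6-triisopropylbenzoate
Product: 17 (2R,15S,16E,18S)-henicosa-16,20-diene-2,15,18-triol, via lithiated butenyl ester 12 (not isolated), via dienyl diboronate 13 (not isolated), via lithiated chain ester 14 (not isolated), via bis(allylboronate) 15 (not isolated), via diol TES ether 16 (not isolated)
Conditions: 11 (1.0 equiv), s-BuLi, (+)-sparteine, Et2O, −78 °C; trans-pinBCH=CHBpin (1.0 equiv), −78 → 35 °C; re-cool, add to 9/s-BuLi/(+)-sparteine, Et2O, −78 → 35 °C; NaOH, H2O2, THF, 0 °C; PPTS, MeOH, rt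
Reagents that add atoms: trans-1,2-bis(pinacolatoboryl)ethene, CC1(C)OB(/C=C/B2OC(C)(C)C(C)(C)O2)OC1(C)C; hydrogen peroxide, OO
Why: Proposed new method: a one-flask double lithiation–borylation on a 1,2-diborylethene, in which each (+)-sparteine-controlled α-lithiated TIB ester adds to boron with retention and the alkenyl carbon then shifts 1,2 from boron to carbon anti to the leaving carboxylate (inversion), forming C5–C6 and then C7–C8 and giving C5 and C8 as S after stereoretentive C–B oxidation; the first boronate complex is anionic and deactivates the conjugated second boron, so one equivalent adds once, and the second carbenoid prefers the unhindered alkenyl boron of 13 over its secondary allylic boron; the closest known reactions are Hoppe–Aggarwal lithiation–borylation of vinylboronic esters to α-substituted allylboronates and site-selective homologation of bis(boronic esters).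

**Step 6**
Reactants: 17 (2R,15S,16E,18S)-henicosa-16,20-diene-2,15,18-triol
Product: 18 (2R,15S,16R,17R,18S)-16,17-epoxyhenicos-20-ene-2,15,18-triol
Conditions: D-fructose-derived Shi ketone (30 mol%), Oxone (2KHSO5·KHSO4·K2SO4), K2CO3, Bu4NHSO4, MeCN/(MeO)2CH2/aq. borate buffer, 0 °C
Reagents that add atoms: potassium peroxymonosulfate (Oxone), [K+].[O-]S(=O)(=O)OO
Why: Shi asymmetric epoxidation (chiral dioxirane, spiro transition state) takes the trans-disubstituted alkene over the terminal one and gives the (R,R)-oxirane; this is also the threo face favoured by hydrogen bonding to both allylic hydroxyls, so reagent and substrate control are matched.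

**Step 7**
Reactants: 18 (2R,15S,16R,17R,18S)-16,17-epoxyhenicos-20-ene-2,15,18-triol
Product: 19 (2R,15S,16R,17R,18S)-16,17-epoxy-15,18-dihydroxyhenicos-20-en-2-yl prop-2-enoate
Conditions: Novozym 435 (immobilised Candida antarctica lipase B), vinyl acrylate, BHT, MTBE, 40 °C
Reagents that add atoms: vinyl acrylate, C=CC(=O)OC=C
Why: Lipase-catalysed transesterification follows the Kazlauskas rule and acylates only the unhindered (R)-methyl carbinol, the two epoxy carbinols having two large substituents each; it is irreversible because vinyl alcohol tautomerises to acetaldehyde.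

**Step 8**
Reactants: 19 (2R,15S,16R,17R,18S)-16,17-epoxy-15,18-dihydroxyhenicos-20-en-2-yl prop-2-enoate
Product: 20 (2R,15S,16S,17S,18S)-16,17-epoxy-15,18-bis(triethylsilyloxy)henicos-20-en-2-yl prop-2-enoate
Conditions: TESCl, imidazole, DMAP (cat.), DMF, rt
Reagents that add atoms: triethylsilyl chloride, CC[Si](Cl)(CC)CC
Why: Standard silylation masks both hydroxyls, which the oxophilic Mo alkylidene of step 9 does not tolerate, without touching epoxide or acrylate.

**Step 9**
Reactants: 20 (2R,15S,16S,17S,18S)-16,17-epoxy-15,18-bis(triethylsilyloxy)henicos-20-en-2-yl prop-2-enoate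
Product: 21 (2Z,5S,6S,7S,8S,21R)-6,7-epoxy-5,8-bis(triethylsilyloxy)docos-2-en-21-olide
Conditions: Mo(NC6F5)(CHCMe2Ph)(2,5-Me2C4H2N)[O-2,6-(2,4,6-iPr3C6H2)2C6H3] (7.5 mol%), toluene (1 mM), 22 °C, 30 torr
Reagents that add atoms: none
Why: Kinetically Z-selective macrocyclic ring-closing metathesis with a Mo monoaryloxide pyrrolide alkylidene (the large aryloxide forces both metallacyclobutane substituents to the same side) closes the 22-membered ring at C2=C3 with loss of ethene.

**Step 10**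
Reactants: 21 (2Z,5S,6S,7S,8S,21R)-6,7-epoxy-5,8-bis(triethylsilyloxy)docos-2-en-21-olide
Product: 22 CIML C, (2Z,5S,6R,7R,8S,21R)-6,7-epoxy-5,8-dihydroxydocos-2-en-21-olide
Conditions: HF·pyridine, pyridine, THF, 0 °C → rt
Reagents that add atoms: none
Why: Buffered fluoride desilylation frees O5 and O8 under non-basic conditions, avoiding translactonisation to the six-membered lactone and Payne rearrangement.

**Compound list**
1 | 5-bromopentan-1-ol | OCCCCCBr | starting material
2 | 5-bromopentyl 2,4,6-triisopropylbenzoate | BrCCCCCOC(=O)c1c(C(C)C)cc(C(C)C)cc1C(C)C | intermediate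
3 | 7-bromohept-1-ene | C=CCCCCCBr | starting material
4 | (R)-2-methyloxirane | C[C@@H]1CO1 | starting material
5 | hept-6-enylmagnesium bromide | C=CCCCCC[Mg]Br | intermediate (not isolated)
6 | bromomagnesium (R)-dec-9-en-2-olate | C[C@@H](O[Mg]Br)CCCCCCC=C | intermediate (not isolated)
7 | (R)-triethyl(dec-9-en-2-yloxy)silane | C[C@@H](O[Si](CC)(CC)CC)CCCCCCC=C | intermediate
8 | 9-[(9R)-9-(triethylsilyloxy)decyl]-9-borabicyclo[3.3.1]nonane | C[C@@H](O[Si](CC)(CC)CC)CCCCCCCCB1C2CCCC1CCC2 | intermediate (not isolated)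
9 | (R)-14-(triethylsilyloxy)pentadecyl 2,4,6-triisopropylbenzoate | C[C@@H](O[Si](CC)(CC)CC)CCCCCCCCCCCCCOC(=O)c1c(C(C)C)cc(C(C)C)cc1C(C)C | intermediate
10 | but-3-en-1-ol | C=CCCO | starting material
11 | but-3-enyl 2,4,6-triisopropylbenzoate | C=CCCOC(=O)c1c(C(C)C)cc(C(C)C)cc1C(C)C | intermediate
12 | (R)-1-lithiobut-3-enyl 2,4,6-triisopropylbenzoate (sparteine complex) | [Li][C@@H](OC(=O)c1c(C(C)C)cc(C(C)C)cc1C(C)C)CC=C | intermediate (not isolated)
13 | (S,E)-1,3-bis(pinacolatoboryl)hexa-1,5-diene | C=CC[C@H](B1OC(C)(C)C(C)(C)O1)/C=C/B1OC(C)(C)C(C)(C)O1 | intermediate (not isolated)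
14 | (1R,14R)-1-lithio-14-(triethylsilyloxy)pentadecyl 2,4,6-triisopropylbenzoate (sparteine complex) | [Li][C@@H](OC(=O)c1c(C(C)C)cc(C(C)C)cc1C(C)C)CCCCCCCCCCCC[C@@H](C)O[Si](CC)(CC)CC | intermediate (not isolated)
15 | (4S,5E,7S,20R)-4,7-bis(pinacolatoboryl)-20-(triethylsilyloxy)henicosa-1,5-diene | C=CC[C@H](B1OC(C)(C)C(C)(C)O1)/C=C/[C@@H](B1OC(C)(C)C(C)(C)O1)CCCCCCCCCCCC[C@@H](C)O[Si](CC)(CC)CC | intermediate (not isolated)
16 | (2R,15S,16E,18S)-2-(triethylsilyloxy)henicosa-16,20-diene-15,18-diol | C=CC[C@H](O)/C=C/[C@@H](O)CCCCCCCCCCCC[C@@H](C)O[Si](CC)(CC)CC | intermediate (not isolated)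
17 | (2R,15S,16E,18S)-henicosa-16,20-diene-2,15,18-triol | C[C@@H](O)CCCCCCCCCCCC[C@H](O)/C=C/[C@@H](O)CC=C | intermediate
18 | (2R,15S,16R,17R,18S)-16,17-epoxyhenicos-20-ene-2,15,18-triol | C[C@@H](O)CCCCCCCCCCCC[C@H](O)[C@H]1O[C@@H]1[C@@H](O)CC=C | intermediate
19 | (2R,15S,16R,17R,18S)-16,17-epoxy-15,18-dihydroxyhenicos-20-en-2-yl prop-2-enoate | C[C@@H](OC(=O)C=C)CCCCCCCCCCCC[C@H](O)[C@H]1O[C@@H]1[C@@H](O)CC=C | intermediate
20 | (2R,15S,16S,17S,18S)-16,17-epoxy-15,18-bis(triethylsilyloxy)henicos-20-en-2-yl prop-2-enoate | C[C@@H](OC(=O)C=C)CCCCCCCCCCCC[C@H](O[Si](CC)(CC)CC)[C@H]1O[C@@H]1[C@@H](O[Si](CC)(CC)CC)CC=C | intermediate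
21 | (2Z,5S,6S,7S,8S,21R)-6,7-epoxy-5,8-bis(triethylsilyloxy)docos-2-en-21-olide | C[C@@H]1CCCCCCCCCCCC[C@H](O[Si](CC)(CC)CC)[C@H]2O[C@@H]2[C@@H](O[Si](CC)(CC)CC)C/C=C\C(=O)O1 | intermediate
22 | CIML C, (2Z,5S,6R,7R,8S,21R)-6,7-epoxy-5,8-dihydroxydocos-2-en-21-olide | C[C@@H]1CCCCCCCCCCCC[C@H](O)[C@H]2O[C@@H]2[C@@H](O)C/C=C\C(=O)O1 | target

**Step count**
Total: 10 steps. Longest linear sequence: 8 steps (2, 3, 5, 6, 7, 8, 9, 10).

**Three steps most likely to fail**

Step 5 (the proposed new double 1,2-shift; risks are double addition to the diboron reagent, wrong-boron attack in the second stage, and slow alkenyl migration). The fallback sets out from 9 and comes back at 17, using the known single lithiation–borylation with a preformed alkenylboronate. Bought 3-(trimethylsilyl)prop-2-ynal F1 is allylated with (−)-B-allyldiisopinocampheylborane to (S)-1-(trimethylsilyl)hex-5-en-1-yn-3-ol F2. K2CO3/MeOH then TESCl/imidazole give (S)-triethyl(hex-5-en-1-yn-3-yloxy)silane F3. Cp2ZrHCl-catalysed hydroboration of the alkyne with pinacolborane gives the (S,E)-alkenylboronate F4. Compound 9 is lithiated (s-BuLi, (+)-sparteine), treated with F4, warmed and oxidised (NaOH, H2O2) to the bis-TES ether F5, and PPTS/MeOH gives 17.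

Step 9 (the Mo alkylidene may not tolerate the oxirane, or E-isomer may leak). The fallback sets out from 18 and comes back at 21, closing the ring by lactonisation after a Still–Gennari olefination. Lipase acetylation (Novozym 435, vinyl acetate) gives the C2 acetate F9, and TESCl/imidazole gives the bis-TES ether F10. Ozonolysis (O3, then PPh3) gives the aldehyde F11. (CF3CH2O)2P(O)CH2CO2Me with KN(SiMe3)2 and 18-crown-6 at −78 °C gives the (Z)-methyl enoate F12. LiOH cleaves the methyl ester and the acetate to the seco acid F13, and Shiina lactonisation (2-methyl-6-nitrobenzoic anhydride, DMAP, high dilution) gives 21.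

Step 6 (diastereo- and chemoselectivity of the epoxidation of a bis-allylic diol). The fallback sets out from 11 and 9 and comes back at 18, using hydroxyl-directed epoxidation followed by inversion. Step 5 is run with (−)-sparteine in both lithiations and stopped before the PPTS treatment, giving the (2R,15R,16E,18R)-diol TES ether F6. Sharpless epoxidation (Ti(OiPr)4, D-(−)-diisopropyl tartrate, t-BuOOH; doubly matched, erythro) gives the all-(R) epoxy diol F7. Double Mitsunobu inversion (4-nitrobenzoic acid, PPh3, DIAD) gives the (15S,18S)-bis(4-nitrobenzoate) F8, and K2CO3/MeOH then PPTS/MeOH give 18.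

**Further compounds**
F1 | step 5 | 3-(trimethylsilyl)prop-2-ynal (bought for the fallback) | C[Si](C)(C)C#CC=O
F2 | step 5 | (S)-1-(trimethylsilyl)hex-5-en-1-yn-3-ol | C[Si](C)(C)C#C[C@@H](O)CC=C
F3 | step 5 | (S)-triethyl(hex-5-en-1-yn-3-yloxy)silane | C#C[C@@H](O[Si](CC)(CC)CC)CC=C
F4 | step 5 | (S,E)-triethyl{[1-(pinacolatoboryl)hexa-1,5-dien-3-yl]oxy}silane | CC1(C)OB(/C=C/[C@@H](O[Si](CC)(CC)CC)CC=C)OC1(C)C
F5 | step 5 | (2R,15S,16E,18S)-2,18-bis(triethylsilyloxy)henicosa-16,20-dien-15-ol | C[C@@H](O[Si](CC)(CC)CC)CCCCCCCCCCCC[C@H](O)/C=C/[C@@H](O[Si](CC)(CC)CC)CC=C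
F6 | step 6 | (2R,15R,16E,18R)-2-(triethylsilyloxy)henicosa-16,20-diene-15,18-diol | C[C@@H](O[Si](CC)(CC)CC)CCCCCCCCCCCC[C@@H](O)/C=C/[C@H](O)CC=C
F7 | step 6 | (2R,15R,16R,17R,18R)-16,17-epoxy-2-(triethylsilyloxy)henicos-20-ene-15,18-diol | C[C@@H](O[Si](CC)(CC)CC)CCCCCCCCCCCC[C@@H](O)[C@H]1O[C@@H]1[C@H](O)CC=C
F8 | step 6 | (2R,15S,16R,17R,18S)-16,17-epoxy-2-(triethylsilyloxy)henicos-20-ene-15,18-diyl bis(4-nitrobenzoate) | C[C@@H](O[Si](CC)(CC)CC)CCCCCCCCCCCC[C@H](OC(=O)c1ccc(cc1)[N+](=O)[O-])[C@H]2O[C@@H]2[C@@H](OC(=O)c1ccc(cc1)[N+](=O)[O-])CC=C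
F9 | step 9 | (2R,15S,16R,17R,18S)-16,17-epoxy-15,18-dihydroxyhenicos-20-en-2-yl acetate | C[C@@H](OC(C)=O)CCCCCCCCCCCC[C@H](O)[C@H]1O[C@@H]1[C@@H](O)CC=C
F10 | step 9 | (2R,15S,16S,17S,18S)-16,17-epoxy-15,18-bis(triethylsilyloxy)henicos-20-en-2-yl acetate | C[C@@H](OC(C)=O)CCCCCCCCCCCC[C@H](O[Si](CC)(CC)CC)[C@H]1O[C@@H]1[C@@H](O[Si](CC)(CC)CC)CC=C
F11 | step 9 | (3S,4S,5S,6S,19R)-19-acetoxy-4,5-epoxy-3,6-bis(triethylsilyloxy)icosanal | C[C@@H](OC(C)=O)CCCCCCCCCCCC[C@H](O[Si](CC)(CC)CC)[C@H]1O[C@@H]1[C@@H](O[Si](CC)(CC)CC)CC=O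
F12 | step 9 | methyl (2Z,5S,6S,7S,8S,21R)-21-acetoxy-6,7-epoxy-5,8-bis(triethylsilyloxy)docos-2-enoate | C[C@@H](OC(C)=O)CCCCCCCCCCCC[C@H](O[Si](CC)(CC)CC)[C@H]1O[C@@H]1[C@@H](O[Si](CC)(CC)CC)C/C=C\C(=O)OC
F13 | step 9 | (2Z,5S,6S,7S,8S,21R)-6,7-epoxy-21-hydroxy-5,8-bis(triethylsilyloxy)docos-2-enoic acid | C[C@@H](O)CCCCCCCCCCCC[C@H](O[Si](CC)(CC)CC)[C@H]1O[C@@H]1[C@@H](O[Si](CC)(CC)CC)C/C=C\C(=O)O
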